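**Plan**
Retrosynthesis: both silyl ethers are removed, then C2–C3 of ring C is cut. C2 is an acetal-level carbon held by O1 and the 4-oxyphenyl ring (a stabilised oxocarbenium ion once ionised), and C3 is the α-carbon of the C4 ketone.
The O1–C2–C3–C4=O array is therefore read as the product of an O-to-C 1,3-shift (Petasis–Ferrier type) of a 2-aryl-4-methylene-4H-1,3-benzodioxin, in which the two aromatic halves are joined by C–O bonds only.
Further cuts: the exocyclic C=CH2 goes back to a lactone C=O; the two acetal C–O bonds of the 1,3-benzodioxin-4-one go back to a salicylic acid and 4-silyloxybenzaldehyde; the acid goes back through CHO oxidation, O-silyl, O-geranyl and C-geranyl bonds to 2,4,6-trihydroxybenzaldehyde.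
Forward: ring A and the 4-oxyphenyl ring are bought and the two geranyl groups are put on first (E alkenes from geranyl bromide and geraniol). The 1,3-dioxinone ring is closed on the only free phenol, the one beside the C-geranyl group, which fixes O1 next to C8; it is then methylenated and rearranged into ring C.
Stereochemistry: the only stereocentre, C2 (S), is created in the rearrangement under control of a chiral phosphate counter-anion; the acetal centre of the precursor is racemic and is erased on ionisation.

Key step: step 7

Remarks on the chemistry: geranyl = (2E)-3,7-dimethylocta-2,6-dien-1-yl; TBS = tert-butyldimethylsilyl. Compounds 10 and 11 are racemic at the acetal carbon. The sense of induction of the chiral acid in step 7 cannot be predicted with certainty; whichever antipode of the acid delivers the (2S) product in a first run is taken.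

Step 1
Reactants: 1 2,4,6-trihydroxybenzaldehyde; 2 geranyl bromide
Product: 3 3-geranyl-2,4,6-trihydroxybenzaldehyde
Conditions: 2 (1 equiv), 1 (3 equiv), DBU, THF, 0 °C to rt
Reagents that add atoms: none
Why: Base-mediated C-alkylation of a phloroglucinol-type phenoxide with an allylic bromide is the standard entry to C-geranylated acylphloroglucinols; 1 is symmetrical so only one mono-C-alkyl isomer can form, excess 1 limits double alkylation, and SN2 attack keeps the E double bond of 2.

Step 2
Reactants: 3 3-geranyl-2,4,6-trihydroxybenzaldehyde; 4 geraniol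
Product: 5 3-geranyl-4-(geranyloxy)-2,6-dihydroxybenzaldehyde
Conditions: 4, PPh3, DIAD, THF, 0 °C to rt
Reagents that add atoms: none
Why: Mitsunobu etherification should take the most acidic phenol, the 4-OH para to the formyl group, while the two ortho hydroxyls are deactivated by hydrogen bonding to the formyl oxygen; SN2 displacement at the primary allylic carbon of geraniol keeps the E geometry and the neutral medium avoids further C-alkylation.

Step 3
Reactants: 5 3-geranyl-4-(geranyloxy)-2,6-dihydroxybenzaldehyde
Product: 6 6-(TBS-oxy)-3-geranyl-4-(geranyloxy)-2-hydroxybenzaldehyde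
Conditions: TBSCl (1.05 equiv), imidazole, DMF, 0 °C
Reagents that add atoms: tert-butyldimethylsilyl chloride, CC(C)(C)[Si](C)(C)Cl
Why: Silylation with a bulky silyl chloride should distinguish the two ortho hydroxyls on steric grounds, since the 6-OH has a ring hydrogen as second neighbour whereas the 2-OH sits between the formyl group and the geranyl CH2 and stays as the chelated phenol that later becomes O1.

Step 4
Reactants: 6 6-(TBS-oxy)-3-geranyl-4-(geranyloxy)-2-hydroxybenzaldehyde
Product: 7 6-(TBS-oxy)-3-geranyl-4-(geranyloxy)-2-hydroxybenzoic acid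
Conditions: NaClO2, NaH2PO4, 2-methyl-2-butene (large excess), t-BuOH/H2O, 0 °C to rt
Reagents that add atoms: sodium chlorite, [Na+].[O-]Cl=O
Why: Lindgren–Pinnick oxidation converts the aldehyde to the acid without touching the silyl ether, and the large excess of 2-methyl-2-butene should scavenge hypochlorous acid before it attacks the geranyl double bonds or the electron-rich ring.

Step 5
Reactants: 7 6-(TBS-oxy)-3-geranyl-4-(geranyloxy)-2-hydroxybenzoic acid; 8 4-(TBS-oxy)benzaldehyde
Product: 10 5-(TBS-oxy)-2-[4-(TBS-oxy)phenyl]-8-geranyl-7-(geranyloxy)-4H-1,3-benzodioxin-4-one (racemic), via bis(trimethylsilyl) derivative 9 (not isolated)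
Conditions: HMDS, CH2Cl2, rt, then evaporation; 8, TMSOTf (cat.), CH2Cl2, −78 °C
Reagents that add atoms: none
Why: Silyl-transfer acetalization of a bis-silylated hydroxy acid with an aldehyde under catalytic TMSOTf is the standard way to the dioxanones used for Petasis–Ferrier rearrangements and needs no protic acid; only the 2-OH is free, so the acetal oxygen O1 is necessarily the one beside the C-geranyl group, and the new acetal centre forms racemic, which is of no consequence.

Step 6
Reactants: 10 5-(TBS-oxy)-2-[4-(TBS-oxy)phenyl]-8-geranyl-7-(geranyloxy)-4H-1,3-benzodioxin-4-one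
Product: 11 5-(TBS-oxy)-2-[4-(TBS-oxy)phenyl]-8-geranyl-7-(geranyloxy)-4-methylidene-4H-1,3-benzodioxine (racemic)
Conditions: Cp2TiMe2, toluene, 65 °C, dark; filtration through basic alumina, used at once
Reagents that add atoms: dimethyltitanocene, [CH3-].[CH3-].[Ti+4].c1cc[cH-]c1.c1cc[cH-]c1
Why: Petasis methylenation converts lactone carbonyls to exocyclic enol ethers through Cp2Ti=CH2 under non-acidic, non-nucleophilic conditions, so the acylal ring is not opened and the silyl ethers, the allyl aryl ether and the isolated alkenes should be left alone.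

Step 7
Reactants: 11 5-(TBS-oxy)-2-[4-(TBS-oxy)phenyl]-8-geranyl-7-(geranyloxy)-4-methylidene-4H-1,3-benzodioxine
Product: 13 (2S)-5-(TBS-oxy)-2-[4-(TBS-oxy)phenyl]-8-geranyl-7-(geranyloxy)-2,3-dihydro-4H-chromen-4-one, via enol oxocarbenium ion pair 12 (not isolated)
Conditions: 3,3'-bis(2,4,6-triisopropylphenyl)-1,1'-binaphthyl-2,2'-diyl hydrogen phosphate (10 mol %, the appropriate enantiomer for the (2S) product), 4 Å molecular sieves, toluene, −40 to 0 °C
Reagents that add atoms: none
Why: Proposed new method: the chiral phosphoric acid protonates the enol-ether oxygen O3 of 11 and the C2–O3 bond ionises, which is easy because C2 is stabilised by O1 and by the 4-silyloxyphenyl ring, to give ion pair 12 in which the freed enol is hydrogen-bonded to the phosphate that also pairs with the oxocarbenium ion; attack of the enol carbon C3 on C2 then forms the C2–C3 bond and the C4 ketone. The closest known reaction types are the Petasis–Ferrier rearrangement of 4-methylene-1,3-dioxanes to tetrahydropyran-4-ones under Me2AlCl and the chiral-phosphoric-acid-catalysed Petasis–Ferrier-type rearrangements of hemiaminal vinyl ethers and of seven-membered cyclic vinyl acetals; an enantioselective version on a 4-methylene-1,3-benzodioxin leading to a flavanone is not known. Ring C closes in a 6-(enolendo)-endo-trig mode. The C2 stereocentre is set by the chiral phosphate counter-anion, which has to hold the enol and cover one face of the planar oxocarbenium ion; the racemic acetal centre of 11 is destroyed on ionisation, so both enantiomers of 11 should converge on one product. The step needs C- over O-recombination, enol attack in preference to Prins-type capture of C2 by the neighbouring C8 geranyl double bond, and no protonation of the geranyl alkenes: O-return only regenerates 11, the enol is released directly beside the cation and is far more nucleophilic than a trisubstituted alkene, the strongly stabilised cation allows a weak acid and low temperature, and the sieves exclude water that would hydrolyse the enol acetal.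

Step 8
Reactants: 13 (2S)-5-(TBS-oxy)-2-[4-(TBS-oxy)phenyl]-8-geranyl-7-(geranyloxy)-2,3-dihydro-4H-chromen-4-one
Product: 14 (2S)-8-geranyl-7-(geranyloxy)-5-hydroxy-2-(4-hydroxyphenyl)-2,3-dihydro-4H-chromen-4-one (target)
Conditions: TBAF, AcOH (1:1), THF, 0 °C
Reagents that add atoms: none
Why: Fluoride cleaves both aryl silyl ethers at 0 °C, and buffering with acetic acid should keep the medium from becoming basic enough to open the flavanone to the chalcone, so the C2 stereocentre is not scrambled and the geranyl groups are untouched.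

**Compound list**
1 | 2,4,6-trihydroxybenzaldehyde | O=Cc1c(O)cc(O)cc1O | starting material
2 | geranyl bromide, (2E)-1-bromo-3,7-dimethylocta-2,6-diene | CC(C)=CCC/C(C)=C/CBr | starting material
3 | 3-geranyl-2,4,6-trihydroxybenzaldehyde | O=Cc1c(O)cc(O)c(C/C=C(\C)CCC=C(C)C)c1O | intermediate
4 | geraniol, (2E)-3,7-dimethylocta-2,6-dien-1-ol | CC(C)=CCC/C(C)=C/CO | starting material
5 | 3-geranyl-4-(geranyloxy)-2,6-dihydroxybenzaldehyde | O=Cc1c(O)cc(OC/C=C(\C)CCC=C(C)C)c(C/C=C(\C)CCC=C(C)C)c1O | intermediate
6 | 6-(TBS-oxy)-3-geranyl-4-(geranyloxy)-2-hydroxybenzaldehyde | O=Cc1c(O[Si](C)(C)C(C)(C)C)cc(OC/C=C(\C)CCC=C(C)C)c(C/C=C(\C)CCC=C(C)C)c1O | intermediate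
7 | 6-(TBS-oxy)-3-geranyl-4-(geranyloxy)-2-hydroxybenzoic acid | OC(=O)c1c(O[Si](C)(C)C(C)(C)C)cc(OC/C=C(\C)CCC=C(C)C)c(C/C=C(\C)CCC=C(C)C)c1O | intermediate
8 | 4-(TBS-oxy)benzaldehyde | O=Cc1ccc(O[Si](C)(C)C(C)(C)C)cc1 | starting material
9 | trimethylsilyl 6-(TBS-oxy)-3-geranyl-4-(geranyloxy)-2-(trimethylsilyloxy)benzoate | C[Si](C)(C)OC(=O)c1c(O[Si](C)(C)C(C)(C)C)cc(OC/C=C(\C)CCC=C(C)C)c(C/C=C(\C)CCC=C(C)C)c1O[Si](C)(C)C | intermediate
10 | 5-(TBS-oxy)-2-[4-(TBS-oxy)phenyl]-8-geranyl-7-(geranyloxy)-4H-1,3-benzodioxin-4-one, racemic at C2 | O=C1OC(c2ccc(O[Si](C)(C)C(C)(C)C)cc2)Oc2c(C/C=C(\C)CCC=C(C)C)c(OC/C=C(\C)CCC=C(C)C)cc(O[Si](C)(C)C(C)(C)C)c21 | intermediate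
11 | 5-(TBS-oxy)-2-[4-(TBS-oxy)phenyl]-8-geranyl-7-(geranyloxy)-4-methylidene-4H-1,3-benzodioxine, racemic at C2 | C=C1OC(c2ccc(O[Si](C)(C)C(C)(C)C)cc2)Oc2c(C/C=C(\C)CCC=C(C)C)c(OC/C=C(\C)CCC=C(C)C)cc(O[Si](C)(C)C(C)(C)C)c21 | intermediate
12 | ring-opened enol/aryloxycarbenium cation, ion-paired with the chiral phosphate | C=C(O)c1c(O[Si](C)(C)C(C)(C)C)cc(OC/C=C(\C)CCC=C(C)C)c(C/C=C(\C)CCC=C(C)C)c1[O+]=Cc1ccc(O[Si](C)(C)C(C)(C)C)cc1 | intermediate
13 | (2S)-5-(TBS-oxy)-2-[4-(TBS-oxy)phenyl]-8-geranyl-7-(geranyloxy)-2,3-dihydro-4H-chromen-4-one | CC(C)=CCC/C(C)=C/COc1cc(O[Si](C)(C)C(C)(C)C)c2c(c1C/C=C(\C)CCC=C(C)C)O[C@H](c1ccc(O[Si](C)(C)C(C)(C)C)cc1)CC2=O | intermediate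
14 | (2S)-8-geranyl-7-(geranyloxy)-5-hydroxy-2-(4-hydroxyphenyl)-2,3-dihydro-4H-chromen-4-one | CC(C)=CCC/C(C)=C/COc1cc(O)c2c(c1C/C=C(\C)CCC=C(C)C)O[C@H](c1ccc(O)cc1)CC2=O | target

**Step count**
Total steps: 8. Longest linear sequence: 8 steps (1 to 14).

**Steps most likely to fail**

Step 7 (new method). The ion pair may give poor facial discrimination; the C2 cation may be captured by the C8 geranyl double bond in a Prins-type closure; the enol acetal may be lost by hydrolysis. The fallback uses known chemistry and sets out from 11. Treatment with Me2AlCl in CH2Cl2 at −78 °C, the classical Petasis–Ferrier conditions, binds O3 to aluminium and generates the aluminium enolate directly beside the cation; this should give the racemic flavanone F1. Preparative chromatography on an amylose tris(3,5-dimethylphenylcarbamate) phase would then separate the enantiomers: the (2S) enantiomer is 13, where the route is rejoined, and the (2R) enantiomer F2 could be recycled by base-mediated racemisation through the chalcone.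

Step 6. The hindered, electron-rich lactone carbonyl (peri silyloxy group) may be methylenated incompletely, or the acid-labile enol acetal may decompose on isolation. The fallback sets out from 10 and uses the lactone as an acyl donor instead of a carbonyl to be olefinated; it gives up the C2–C3 closure. Methylenetriphenylphosphorane (THF, 0 °C) should be C-acylated by 10 to give the stabilised keto ylide F3 with release of aldehyde 8. Heating F3 with 8 (extra 8 added) in toluene should give, by Wittig reaction, the 2'-hydroxychalcone F4. NaOAc in ethanol at rt should close F4 by oxa-Michael addition to the racemic flavanone F1; only one ortho hydroxyl is free, so the regiochemistry is kept. Resolution on the chiral phase as above returns to the route at 13.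

Step 5. Acetalization at the hindered, chelated 2-OH may be slow, with competing decarboxylation of the electron-rich salicylic acid. The fallback sets out from 7 and 8 and replaces the kinetic silyl-transfer process by acetal exchange under thermodynamic control. Aldehyde 8 is first converted with HC(OMe)3 and catalytic pyridinium p-toluenesulfonate to its dimethyl acetal F5. Acid 7 and F5 are then equilibrated with catalytic pyridinium p-toluenesulfonate in toluene at 50 °C over 5 Å molecular sieves, which take up methanol; this should give 10, where the route is rejoined.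

Further compounds
F1 | step 7 | racemic 5-(TBS-oxy)-2-[4-(TBS-oxy)phenyl]-8-geranyl-7-(geranyloxy)-2,3-dihydro-4H-chromen-4-one | CC(C)=CCC/C(C)=C/COc1cc(O[Si](C)(C)C(C)(C)C)c2c(c1C/C=C(\C)CCC=C(C)C)OC(c1ccc(O[Si](C)(C)C(C)(C)C)cc1)CC2=O
F2 | step 7 | (2R)-5-(TBS-oxy)-2-[4-(TBS-oxy)phenyl]-8-geranyl-7-(geranyloxy)-2,3-dihydro-4H-chromen-4-one | CC(C)=CCC/C(C)=C/COc1cc(O[Si](C)(C)C(C)(C)C)c2c(c1C/C=C(\C)CCC=C(C)C)O[C@@H](c1ccc(O[Si](C)(C)C(C)(C)C)cc1)CC2=O
F3 | step 6 | 1-[6-(TBS-oxy)-3-geranyl-4-(geranyloxy)-2-hydroxyphenyl]-2-(triphenylphosphoranylidene)ethanone | O=C(C=P(c1ccccc1)(c1ccccc1)c1ccccc1)c1c(O[Si](C)(C)C(C)(C)C)cc(OC/C=C(\C)CCC=C(C)C)c(C/C=C(\C)CCC=C(C)C)c1O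
F4 | step 6 | (2E)-1-[6-(TBS-oxy)-3-geranyl-4-(geranyloxy)-2-hydroxyphenyl]-3-[4-(TBS-oxy)phenyl]prop-2-en-1-one | O=C(/C=C/c1ccc(O[Si](C)(C)C(C)(C)C)cc1)c1c(O[Si](C)(C)C(C)(C)C)cc(OC/C=C(\C)CCC=C(C)C)c(C/C=C(\C)CCC=C(C)C)c1O
F5 | step 5 | 4-(TBS-oxy)benzaldehyde dimethyl acetal | COC(OC)c1ccc(O[Si](C)(C)C(C)(C)C)cc1
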